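**Plan**

1. Numbering (germacrane locants, used for the six-membered precursors too): C1–C3 = CH2, C4 = C(CH3)OH, C5 = CHOH, C6 = CH–O–acyl, C7 = CH–C11(CH3)2OH, C8–C9 = CH2, C10 = CH(CH3). The target is the (4R,5S,6R,7R,10S) isomer and the ester is the (Z)-2-methylbut-2-enoate (angelate).
2. Enabling feature: the ring segment C9–C10–C1–C2 carries only the C10 methyl, and C3 and C8 at its ends are 1,6-related across the cyclodecane. A bond C3–C8 (absent from the target) turns the ring into a p-menthane-type cyclohexane C3–C8 that holds all four oxygenated stereocentres C4–C7.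
3. Retrosynthesis: cut the C6–O acyl bond; cut ring bond C1–C10 while re-forming C3–C8 (retro anionic oxy-Cope, with the C3 oxygen and the C2=C3/C8=C9 unsaturation as removable traces); cut C3–vinyl and C8–allyl; trace the cyclohexanone to (S)-carvone.
4. Forward: (S)-carvone → C11 hydration → C4/C5 syn-dihydroxylation → C5=C6 alkene → epoxide → trans-diaxial opening by BnOH at C6 → acetonide → C8 allylation, C3 vinylation, allyl to (E)-propenyl → [3,3] ring expansion 6 → 10 (the only ring of the target arises here) → removal of C3–OTf, both alkenes and Bn → angelate → deprotection.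
5. Stereochemistry: C7 from (S)-carvone; C4, C5, C6 by substrate control on the cyclohexane chair with the C7 side chain equatorial; C10 by chirality transfer through the chair transition state of the ring expansion; the Z ester alkene comes with angelic acid.

Key step: step 11

**Route**

Step 1
Reactants: 1 (S)-(+)-carvone
Product: 2 (5S)-5-(2-hydroxypropan-2-yl)-2-methylcyclohex-2-en-1-one
Conditions: Co(acac)2 (cat.), PhSiH3, O2 (1 atm), THF, rt
Reagents that add atoms: dioxygen O=O
Why: Mukaiyama hydration (metal-hydride hydrogen-atom transfer, then trapping of the tertiary radical by O2) should hydrate the electron-rich 1,1-disubstituted isopropenyl group in the Markovnikov sense and leave the enone and the C7 stereocentre alone.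

Step 2
Reactants: 2 (5S)-5-(2-hydroxypropan-2-yl)-2-methylcyclohex-2-en-1-one
Product: 3 (5S)-2-methyl-5-[2-(triethylsilyloxy)propan-2-yl]cyclohex-2-en-1-one
Conditions: TESOTf, 2,6-lutidine, CH2Cl2, −78 °C
Reagents that add atoms: triethylsilyl trifluoromethanesulfonate CC[Si](CC)(CC)OS(=O)(=O)C(F)(F)F
Why: Silylation of the tertiary alcohol prevents its later attack on the epoxide (bridged-ether formation) and makes the C7 substituent a conformational anchor; at −78 °C O-silylation should outrun silyl enol ether formation.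

Step 3
Reactants: 3 (5S)-2-methyl-5-[2-(triethylsilyloxy)propan-2-yl]cyclohex-2-en-1-one
Product: 4 (2S,3S,5S)-2,3-dihydroxy-2-methyl-5-[2-(triethylsilyloxy)propan-2-yl]cyclohexan-1-one
Conditions: K2OsO2(OH)4 (2 mol %), NMO, citric acid, t-BuOH–H2O, rt
Reagents that add atoms: N-methylmorpholine N-oxide C[N+]1([O-])CCOCC1; water O
Why: Upjohn syn-dihydroxylation (citric acid variant for the electron-poor trisubstituted enone) should add to C4=C5 on the face trans to the equatorial C7 side chain, the face also used in the Weitz–Scheffer epoxidation of carvone, which sets the tertiary C4 carbinol and places the C5 hydroxyl axial.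

Step 4
Reactants: 4 (2S,3S,5S)-2,3-dihydroxy-2-methyl-5-[2-(triethylsilyloxy)propan-2-yl]cyclohexan-1-one
Product: 6 (2S,5R)-2-hydroxy-2-methyl-5-[2-(triethylsilyloxy)propan-2-yl]cyclohex-3-en-1-one, via mesylate 5 (not isolated)
Conditions: MsCl, Et3N, CH2Cl2, −20 °C; then DBU, PhMe, 80 °C
Reagents that add atoms: methanesulfonyl chloride CS(=O)(=O)Cl (its atoms are in 5 only)
Why: Selective sulfonylation of the only secondary hydroxyl (C5) and E2 elimination; the axial mesylate is anti-periplanar to the axial C6 hydrogen and C4 has no hydrogen, so only the C5=C6 alkene can form and the C4 stereocentre stays.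

Step 5
Reactants: 6 (2S,5R)-2-hydroxy-2-methyl-5-[2-(triethylsilyloxy)propan-2-yl]cyclohex-3-en-1-one
Product: 7 (1S,2S,5R,6S)-2-hydroxy-2-methyl-5-[2-(triethylsilyloxy)propan-2-yl]-7-oxabicyclo[4.1.0]heptan-3-one
Conditions: VO(acac)2 (5 mol %), t-BuOOH, CH2Cl2, 0 °C → rt
Reagents that add atoms: tert-butyl hydroperoxide CC(C)(C)OO
Why: Hydroxyl-directed vanadium-catalysed epoxidation of the tertiary allylic alcohol should deliver oxygen cis to the C4 hydroxyl, on the face that is also trans to the C7 side chain and opposite to the axial C4 methyl, which sets the configuration of the C5 oxygen.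

Step 6
Reactants: 7 (1S,2S,5R,6S)-2-hydroxy-2-methyl-5-[2-(triethylsilyloxy)propan-2-yl]-7-oxabicyclo[4.1.0]heptan-3-one
Product: 8 (2S,3S,4R,5R)-4-(benzyloxy)-2,3-dihydroxy-2-methyl-5-[2-(triethylsilyloxy)propan-2-yl]cyclohexan-1-one
Conditions: BnOH (5 equiv), Yb(OTf)3 (10 mol %), CH2Cl2, 0 °C → rt
Reagents that add atoms: benzyl alcohol OCc1ccccc1
Why: Lewis-acid-catalysed alcoholysis of the epoxide should follow the Fürst–Plattner rule in the half-chair with the C7 side chain equatorial (C5 is also shielded by the adjacent quaternary carbinol carbon), so benzyl alcohol attacks C6 with inversion and gives the trans-diaxial C5-OH/C6-OBn pair.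

Step 7
Reactants: 8 (2S,3S,4R,5R)-4-(benzyloxy)-2,3-dihydroxy-2-methyl-5-[2-(triethylsilyloxy)propan-2-yl]cyclohexan-1-one
Product: 9 acetonide of 8 (cis-fused 2,2-dimethyl-1,3-dioxolane across the C4 and C5 oxygens)
Conditions: Me2C(OMe)2, PPTS (cat.), CH2Cl2, rt
Reagents that add atoms: 2,2-dimethoxypropane COC(C)(C)OC
Why: Acid-catalysed transacetalisation closes the cis C4/C5 diol to a cis-fused dioxolane, which protects both hydroxyls for the basic steps and leaves C8 as the only enolisable position.

Step 8
Reactants: 9 acetonide ketone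
Product: 11 C8-allyl ketone (allyl trans to the C7 side chain), via lithium enolate 10 (not isolated)
Conditions: LDA, THF, −78 °C; then allyl bromide, DMPU, −78 → −20 °C
Reagents that add atoms: lithium diisopropylamide [Li+].CC(C)[N-]C(C)C; allyl bromide C=CCBr
Why: Kinetic enolate alkylation; the regiodefined lithium enolate (C3=C8) should be allylated on the face trans to the adjacent C7 side chain, giving the equatorial allyl group.

Step 9
Reactants: 11 C8-allyl ketone
Product: 12 tertiary C3 carbinol (hydroxyl cis to the dioxolane oxygens; vinyl trans to the C8 allyl group)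
Conditions: CeCl3, CH2=CHMgBr, THF, −78 → 0 °C; aq. NH4Cl
Reagents that add atoms: vinylmagnesium bromide C=C[Mg]Br
Why: 1,2-Addition of the organocerium reagent (chosen to suppress enolisation of the hindered ketone) should occur by equatorial attack from the convex face, anti to the cis-fused dioxolane and its axial C5 oxygen, giving the axial tertiary hydroxyl and a vinyl group trans to the C8 allyl group.

Step 10
Reactants: 12 allyl vinyl carbinol
Product: 13 (E)-prop-1-enyl vinyl carbinol (both alkenyl groups equatorial and trans)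
Conditions: [CpRu(MeCN)(κ2-P,N-phosphinoimidazole)]PF6 (3 mol %), acetone, 40 °C
Reagents that add atoms: none
Why: Catalytic one-position alkene isomerisation should move the terminal allyl double bond to the thermodynamically preferred (E)-prop-1-enyl position and stop at the branched ring carbon, while the C3 vinyl group has no allylic hydrogen and cannot move.

Step 11
Reactants: 13 (E)-prop-1-enyl vinyl carbinol
Product: 16 ten-membered enol triflate (C3–OTf; ring carbons trans at C2=C3 and at C8=C9; 10S), via potassium alkoxide 14 (not isolated), via potassium enolate 15 (not isolated)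
Conditions: KH, 18-crown-6, THF, 0 °C → rt; then PhNTf2, −78 → 0 °C
Reagents that add atoms: potassium hydride [K+].[H-]; N-phenylbis(trifluoromethanesulfonimide) FC(F)(F)S(=O)(=O)N(c1ccccc1)S(=O)(=O)C(F)(F)F
Why: Deprotonation gives alkoxide 14, whose 3-oxido-1,5-diene unit C1=C2–C3(O⁻)–C8–C9=C10 undergoes the alkoxide-accelerated [3,3]-sigmatropic shift (anionic oxy-Cope rearrangement); the closest known reaction type is the ring expansion of trans-1,2-dialkenylcyclohexanols to (E)-cyclodec-5-enones. The ten-membered ring is closed by forming the σ-bond C1–C10 while the ring bond C3–C8 breaks, a four-carbon ring expansion through a six-membered chair array fused to the cyclohexane, so no end-to-end medium-ring cyclisation is needed. C10 is the only new stereocentre: in the cyclohexane chair that keeps the C7 side chain and both alkenyl groups equatorial (C3–O axial) the transition-state chair is trans-fused, the methyl of the (E)-propenyl group sits equatorial, and the C3/C8 configuration is transferred to (10S) together with an E C8=C9 bond. The step needs chair over boat selectivity, which the trans-diequatorial alkenyl groups and the E-propenyl geometry secure, and a regiodefined enolate, which forms directly at C2=C3 and cannot equilibrate because C4 is quaternary. This enolate has no β-leaving group, so it should last until PhNTf2 traps it as enol triflate 16, which marks the C3 oxygen for removal.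

Step 12
Reactants: 16 ten-membered enol triflate
Product: 17 (E,E)-cyclodeca-2,8-diene (C3–H; acetonide, OBn and OTES unchanged; 10S)
Conditions: Pd(OAc)2 (5 mol %), PPh3, HCO2H, n-Bu3N, DMF, 40 °C
Reagents that add atoms: none
Why: Palladium-catalysed formate reduction of the enol triflate replaces C3–OTf by hydrogen without touching a stereocentre, at a temperature below that at which the (E,E)-cyclodeca-1,5-diene would undergo Cope rearrangement.

Step 13
Reactants: 17 (E,E)-cyclodeca-2,8-diene
Product: 18 saturated cyclodecane with free C6 hydroxyl (C4/C5 acetonide, C11–OTES, 10S)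
Conditions: H2 (1 atm), Pd(OH)2/C, EtOAc, rt
Reagents that add atoms: none
Why: Heterogeneous hydrogenation saturates the two strained E ring alkenes (no new stereocentre arises) and hydrogenolyses the benzyl ether in the same operation; fast uptake at the trans-cycloalkenes should limit double-bond migration towards C10.

Step 14
Reactants: 18 C6 alcohol; 19 angelic acid ((Z)-2-methylbut-2-enoic acid)
Product: 21 protected C6 angelate, via mixed anhydride 20 (not isolated)
Conditions: 19, 2,4,6-Cl3C6H2COCl, Et3N, PhMe, rt; then 18, PhMe, 75 °C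
Reagents that add atoms: 2,4,6-trichlorobenzoyl chloride O=C(Cl)c1c(Cl)cc(Cl)cc1Cl (its atoms are in 20 only)
Why: Yamaguchi-type esterification through the 2,4,6-trichlorobenzoyl mixed anhydride without DMAP is the established way to acylate hindered secondary alcohols with angelic acid without Z to E isomerisation, and the C6 hydroxyl is the only free one.

Step 15
Reactants: 21 protected C6 angelate
Product: 22 (4R,5S,6R,7R,10S)-4,5,11-trihydroxygermacran-6-yl (Z)-2-methylbut-2-enoate (target)
Conditions: aq. HF (48 %), MeCN, 0 °C → rt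
Reagents that add atoms: none
Why: Acidic global deprotection; aqueous HF should cleave the tertiary silyl ether and hydrolyse the acetonide while the angelate and the tertiary carbinols survive, giving the target with all five stereocentres as set.

**Compound list**

1 | (S)-(+)-carvone, (5S)-2-methyl-5-(prop-1-en-2-yl)cyclohex-2-en-1-one | CC1=CC[C@@H](CC1=O)C(C)=C | starting material
2 | (5S)-5-(2-hydroxypropan-2-yl)-2-methylcyclohex-2-en-1-one | CC1=CC[C@@H](CC1=O)C(C)(C)O | intermediate
3 | (5S)-2-methyl-5-[2-(triethylsilyloxy)propan-2-yl]cyclohex-2-en-1-one | CC1=CC[C@@H](CC1=O)C(C)(C)O[Si](CC)(CC)CC | intermediate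
4 | (2S,3S,5S)-2,3-dihydroxy-2-methyl-5-[2-(triethylsilyloxy)propan-2-yl]cyclohexan-1-one (cis-diol trans to the side chain) | C1[C@H](C(C)(C)O[Si](CC)(CC)CC)CC(=O)[C@@](C)(O)[C@H]1O | intermediate
5 | (1S,2S,5S)-2-hydroxy-2-methyl-3-oxo-5-[2-(triethylsilyloxy)propan-2-yl]cyclohexyl methanesulfonate (not isolated) | C1[C@H](C(C)(C)O[Si](CC)(CC)CC)CC(=O)[C@@](C)(O)[C@H]1OS(C)(=O)=O | intermediate
6 | (2S,5R)-2-hydroxy-2-methyl-5-[2-(triethylsilyloxy)propan-2-yl]cyclohex-3-en-1-one | C1=C[C@](C)(O)C(=O)C[C@H]1C(C)(C)O[Si](CC)(CC)CC | intermediate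
7 | (1S,2S,5R,6S)-2-hydroxy-2-methyl-5-[2-(triethylsilyloxy)propan-2-yl]-7-oxabicyclo[4.1.0]heptan-3-one (epoxide cis to OH, trans to the side chain) | [C@H]12[C@H](C(C)(C)O[Si](CC)(CC)CC)CC(=O)[C@@](C)(O)[C@H]1O2 | intermediate
8 | (2S,3S,4R,5R)-4-(benzyloxy)-2,3-dihydroxy-2-methyl-5-[2-(triethylsilyloxy)propan-2-yl]cyclohexan-1-one | c1ccccc1CO[C@@H]2[C@H](C(C)(C)O[Si](CC)(CC)CC)CC(=O)[C@@](C)(O)[C@H]2O | intermediate
9 | acetonide of 8: C3 ketone with cis-fused 2,2-dimethyl-1,3-dioxolane on C4/C5, 6-OBn, 7-C(CH3)2OTES | c1ccccc1CO[C@@H]2[C@H](C(C)(C)O[Si](CC)(CC)CC)CC(=O)[C@@]3(C)OC(C)(C)O[C@@H]23 | intermediate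
10 | lithium enolate of 9 (C3=C8; not isolated) | c1ccccc1CO[C@@H]2[C@H](C(C)(C)O[Si](CC)(CC)CC)C=C([O-])[C@@]3(C)OC(C)(C)O[C@@H]23.[Li+] | intermediate
11 | C8-allyl derivative of 9, allyl trans to the C7 side chain | c1ccccc1CO[C@@H]2[C@H](C(C)(C)O[Si](CC)(CC)CC)[C@@H](CC=C)C(=O)[C@@]3(C)OC(C)(C)O[C@@H]23 | intermediate
12 | C3 tertiary alcohol from 11: 3-vinyl, OH cis to the dioxolane oxygens, vinyl trans to the 8-allyl group | c1ccccc1CO[C@@H]2[C@H](C(C)(C)O[Si](CC)(CC)CC)[C@@H](CC=C)[C@](O)(C=C)[C@@]3(C)OC(C)(C)O[C@@H]23 | intermediate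
13 | as 12 with the 8-allyl group isomerised to (E)-prop-1-enyl | c1ccccc1CO[C@@H]2[C@H](C(C)(C)O[Si](CC)(CC)CC)[C@@H](/C=C/C)[C@](O)(C=C)[C@@]3(C)OC(C)(C)O[C@@H]23 | intermediate
14 | potassium alkoxide of 13 (not isolated) | c1ccccc1CO[C@@H]2[C@H](C(C)(C)O[Si](CC)(CC)CC)[C@@H](/C=C/C)[C@]([O-])(C=C)[C@@]3(C)OC(C)(C)O[C@@H]23.[K+] | intermediate
15 | potassium enolate of the ring-expanded cyclodec-8-en-3-one (C2=C3 enolate, ring carbons trans; 8E; 10S; not isolated) | c1ccccc1CO[C@@H]2[C@H](C(C)(C)O[Si](CC)(CC)CC)/C=C/[C@@H](C)C/C=C(\[O-])/[C@@]3(C)OC(C)(C)O[C@@H]23.[K+] | intermediate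
16 | ten-membered enol triflate: C3–OTf, C2=C3 and C8=C9 with ring carbons trans, (10S)-methyl, 4,5-acetonide, 6-OBn, 11-OTES | c1ccccc1CO[C@@H]2[C@H](C(C)(C)O[Si](CC)(CC)CC)/C=C/[C@@H](C)C/C=C(\OS(=O)(=O)C(F)(F)F)/[C@@]3(C)OC(C)(C)O[C@@H]23 | intermediate
17 | (2E,8E,10S)-germacra-2,8-diene-4,5,6,11-tetrol 4,5-acetonide 6-benzyl ether 11-triethylsilyl ether | c1ccccc1CO[C@@H]2[C@H](C(C)(C)O[Si](CC)(CC)CC)/C=C/[C@@H](C)C/C=C/[C@@]3(C)OC(C)(C)O[C@@H]23 | intermediate
18 | germacrane-4,5,6,11-tetrol 4,5-acetonide 11-triethylsilyl ether (free 6-OH; configuration as in the target) | O[C@@H]1[C@H](C(C)(C)O[Si](CC)(CC)CC)CC[C@@H](C)CCC[C@@]3(C)OC(C)(C)O[C@@H]13 | intermediate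
19 | angelic acid, (Z)-2-methylbut-2-enoic acid | C/C=C(/C)C(=O)O | starting material
20 | angelic 2,4,6-trichlorobenzoic mixed anhydride (not isolated) | C/C=C(/C)C(=O)OC(=O)c1c(Cl)cc(Cl)cc1Cl | intermediate
21 | 6-O-angeloyl derivative of 18 | C/C=C(/C)C(=O)O[C@@H]1[C@H](C(C)(C)O[Si](CC)(CC)CC)CC[C@@H](C)CCC[C@@]3(C)OC(C)(C)O[C@@H]13 | intermediate
22 | (4R,5S,6R,7R,10S)-4,5,11-trihydroxygermacran-6-yl (Z)-2-methylbut-2-enoate | C/C=C(/C)C(=O)O[C@@H]1[C@H](C(C)(C)O)CC[C@@H](C)CCC[C@@](C)(O)[C@H]1O | target

**Step count and risks**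

Total steps: 15. Longest linear sequence: 15 steps from 1 (19 enters in step 14).

Steps most likely to fail:

Step 9. The ketone is flanked by a quaternary and a tertiary carbon, so the vinyl reagent may act as a base (enolisation) or add from the wrong face. The wrong face would give the cis-dialkenyl carbinol, which cannot reach the chair transition state of step 11. Fallback, from 11: Corey–Chaykovsky reaction with dimethylsulfoxonium methylide (Me3S(O)I, NaH, DMSO; reversible addition, CH2 delivered equatorially) should give spiro-epoxide F1 with the oxygen axial. Excess dimethylsulfonium methylide (Me3SI, n-BuLi, THF, −10 °C → rt) should then homologate the oxirane CH2 to a vinyl group (epoxide to allylic alcohol by one carbon) and return to the route at 12.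

Step 11. The crowded potassium alkoxide may fragment (retro-allylation) or rearrange partly through a boat, and O-sulfonylation of the hindered enolate may be slow. Fallback, from 13: neutral thermal oxy-Cope rearrangement (o-dichlorobenzene, 200 °C, sealed tube; tautomerisation of the enol makes it irreversible) should give cyclodecenone F2. Only C2 can be deprotonated, so KHMDS/PhNTf2 should give enol triflate F3 (C2=C3 geometry immaterial). Palladium/formate reduction should give diene F4, and hydrogenation with hydrogenolysis as in step 13 returns to the route at 18.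

Step 6. The Lewis acid may trigger a semipinacol-type shift of the epoxy α-ketol or participation of the silyl ether oxygen, or the alcohol may attack C5. Fallback, from 7: hydrolytic trans-diaxial opening with water (cat. HClO4, THF–H2O, 0 °C) should give triol F5. Acetonide formation (Me2C(OMe)2, PPTS) should select the cis C4/C5 diol over the trans-diaxial C5/C6 pair and give acetonide alcohol F6. Benzylation of the remaining C6 hydroxyl under neutral conditions (2-benzyloxy-1-methylpyridinium triflate, MgO, PhCF3, 85 °C) returns to the route at 9.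

**Further compounds**

F1 | step 9 | spiro-epoxide at C3 of 11 (oxirane oxygen cis to the dioxolane oxygens, CH2 trans to the 8-allyl group) | c1ccccc1CO[C@@H]2[C@H](C(C)(C)O[Si](CC)(CC)CC)[C@@H](CC=C)[C@]4(CO4)[C@@]3(C)OC(C)(C)O[C@@H]23
F2 | step 11 | (8E,10S)-cyclodec-8-en-3-one with 4,5-acetonide, 6-OBn, 11-OTES | c1ccccc1CO[C@@H]2[C@H](C(C)(C)O[Si](CC)(CC)CC)/C=C/[C@@H](C)CCC(=O)[C@@]3(C)OC(C)(C)O[C@@H]23
F3 | step 11 | enol triflate of F2 (C2=C3, geometry not controlled) | c1ccccc1CO[C@@H]2[C@H](C(C)(C)O[Si](CC)(CC)CC)/C=C/[C@@H](C)CC=C(OS(=O)(=O)C(F)(F)F)[C@@]3(C)OC(C)(C)O[C@@H]23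
F4 | step 11 | cyclodeca-2,8-diene from F3 (8E; C2=C3 geometry not controlled) | c1ccccc1CO[C@@H]2[C@H](C(C)(C)O[Si](CC)(CC)CC)/C=C/[C@@H](C)CC=C[C@@]3(C)OC(C)(C)O[C@@H]23
F5 | step 6 | (2S,3S,4R,5R)-2,3,4-trihydroxy-2-methyl-5-[2-(triethylsilyloxy)propan-2-yl]cyclohexan-1-one | O[C@@H]1[C@H](C(C)(C)O[Si](CC)(CC)CC)CC(=O)[C@@](C)(O)[C@H]1O
F6 | step 6 | C4/C5 acetonide of F5 with free C6 hydroxyl | O[C@@H]1[C@H](C(C)(C)O[Si](CC)(CC)CC)CC(=O)[C@@]3(C)OC(C)(C)O[C@@H]13
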